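**Retrosynthetic overview**
1. The strategy rests on the oxolane of the target (O1, C2 aryl, C3 CH2OH, C4 aroyl, C5H2): C2–C3 are read as the reduced form of a configurationally labile α-substituted β-keto ester (the CH2OH carbon at the ester level) and O1–C5 as the acyl bond of a γ-lactone. Ring B is therefore first made as trans lactone ester 9 from racemic aroylsuccinate 7 by transfer hydrogenation with dynamic kinetic resolution and lactonisation.
2. The aroyl carbon (C7) and the C4–C7 bond come from an aldol of the C4 enolate of 9 with aldehyde 12. Only the 3,4-cis aldolate can lactonise onto the C3 ester, so C3 fixes C4 in the cis-fused bis-lactone 15 (ring A).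
3. Both lactones are reduced and the two oxolanes re-closed as ethers (furofuran 18). The ketone and the free CH2OH are then unveiled together by oxidative opening of ring A at its phenolic benzylic carbon (DDQ), while the other aryl ring stays benzyl-capped until the last step.
4. 7 comes from acetosyringone by benzylation, Claisen condensation with dimethyl carbonate and alkylation with methyl bromoacetate; 12 comes from syringaldehyde.
5. Ring order: ring B as lactone (step 4), ring A as lactone (step 6), both rings as ethers (step 8), ring A opened (step 10).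

Key step: step 4

Remark: lignan locants are used for the side atoms (C7′, C8′, C9′ = oxolane C2, C3 and the CH2OH carbon; C8, C9 = oxolane C4, C5; C7 = ketone carbon). It is assumed that step 6 gives mainly the exo C7 epimer, which is the one drawn for 14 to 19; the other epimer would converge with it in step 10, where C7 becomes the ketone carbon.

**Step 1**
Reactants: 1 acetosyringone; 2 benzyl bromide
Product: 3 1-[4-(benzyloxy)-3,5-dimethoxyphenyl]ethan-1-one
Conditions: BnBr, K2CO3, DMF, 60 °C
Reagents that add atoms: benzyl bromide (2), BrCc1ccccc1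
Why: The hindered but acidic phenol is deprotonated by carbonate and O-alkylated by the benzylic bromide (Williamson ether synthesis), which masks the phenol for all base and hydride steps.

**Step 2**
Reactants: 3 1-[4-(benzyloxy)-3,5-dimethoxyphenyl]ethan-1-one; 4 dimethyl carbonate
Product: 5 methyl 3-[4-(benzyloxy)-3,5-dimethoxyphenyl]-3-oxopropanoate
Conditions: NaH, (MeO)2CO, THF, reflux; then aq. HCl
Reagents that add atoms: dimethyl carbonate (4), COC(=O)OC
Why: The methyl ketone enolate is acylated by the carbonate and the reaction is driven by deprotonation of the β-keto ester formed (crossed Claisen condensation).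

**Step 3**
Reactants: 5 methyl 3-[4-(benzyloxy)-3,5-dimethoxyphenyl]-3-oxopropanoate; 6 methyl bromoacetate
Product: 7 dimethyl 2-[4-(benzyloxy)-3,5-dimethoxybenzoyl]butanedioate (racemic)
Conditions: K2CO3, acetone, rt
Reagents that add atoms: methyl bromoacetate (6), COC(=O)CBr
Why: The potassium enolate of the β-keto ester is C-alkylated once by the reactive α-bromo ester (SN2 alkylation of a 1,3-dicarbonyl compound); the new stereocentre is left racemic on purpose because step 4 resolves it dynamically.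

**Step 4**
Reactants: 7 dimethyl 2-[4-(benzyloxy)-3,5-dimethoxybenzoyl]butanedioate (racemic)
Product: 9 methyl (2S,3S)-2-[4-(benzyloxy)-3,5-dimethoxyphenyl]-5-oxooxolane-3-carboxylate, via hydroxy diester 8 (not isolated)
Conditions: RuCl[(S,S)-TsDPEN](p-cymene) (1 mol %), HCO2H/Et3N (5:2), DMF, 40 °C; then TsOH·H2O (cat.), PhMe, 50 °C
Reagents that add atoms: none
Why: In the formic acid/triethylamine buffer the C–H between ketone and ester of 7 enolises, so the two enantiomers interconvert faster than either is reduced; the divalent ruthenium hydride formed from the precatalyst and formate passes hydride and the N–H proton to the Re face of the aryl ketone through the six-membered outer-sphere transition state, the aryl ring lying against the cymene ligand (CH–π contact), which should set C2 as S. Of the two equilibrating α-epimers the one that turns the CH2CO2Me branch away from the catalyst should be reduced faster and give hydroxy diester 8 with the (S) α-centre; this is Noyori–Ikariya asymmetric transfer hydrogenation with dynamic kinetic resolution of an α-substituted β-keto ester, a known reaction class. The new benzylic hydroxyl then attacks the CH2CO2Me carbonyl in a 5-exo-trig acyl substitution that forms O1–C5 and closes the oxolanone ring with loss of methanol, the α-ester being unable to compete because it would give a four-membered ring. The trans placement of aryl and ester on the lactone is expected to be the kinetic outcome from this epimer and is also the more stable one, and since C3 stays α to an ester any cis lactone could be equilibrated to trans. The step needs ketone-face selectivity, secured by the TsDPEN ligand, and racemisation that is fast relative to reduction, secured by the doubly activated C–H and the amine buffer.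

**Step 5**
Reactants: 10 syringaldehyde; 11 allyl bromide
Product: 12 3,5-dimethoxy-4-(prop-2-en-1-yloxy)benzaldehyde
Conditions: allyl bromide, K2CO3, DMF, 50 °C
Reagents that add atoms: allyl bromide (11), C=CCBr
Why: Williamson O-allylation gives an aldehyde whose phenol protection can later be removed without touching the benzyl ether of the other ring.

**Step 6**
Reactants: 9 methyl (2S,3S)-2-[4-(benzyloxy)-3,5-dimethoxyphenyl]-5-oxooxolane-3-carboxylate; 12 3,5-dimethoxy-4-(prop-2-en-1-yloxy)benzaldehyde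
Product: 15 (1S,4S,5S,8S)-4-[4-(benzyloxy)-3,5-dimethoxyphenyl]-8-[3,5-dimethoxy-4-(prop-2-en-1-yloxy)phenyl]-3,7-dioxabicyclo[3.3.0]octane-2,6-dione, via trans aldol adduct 13 (not isolated), via cis aldol adduct 14 (not isolated)
Conditions: LiN(SiMe3)2 (1.05 equiv), THF, −78 °C; 12; −78 → 0 °C; AcOH
Reagents that add atoms: aldehyde 12, O=Cc1cc(OC)c(OCC=C)c(OC)c1
Why: The amide base should remove the more acidic and less hindered lactone C4–H rather than the C3–H next to the ester, and the enolate should add to 12 anti to the C3 ester to give trans aldolate 13; on warming this equilibrates by retro-aldol/aldol with cis aldolate 14, the only one whose alkoxide reaches the C3 CO2Me group (5-exo-trig lactonisation with loss of methoxide), so the mixture drains into the cis-fused bis-lactone and the C3 centre fixes C4 (lactone enolate aldol addition followed by translactonisation).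

**Step 7**
Reactants: 15 the cis-fused bis-lactone
Product: 16 (1S,2R,3R,4S)-1-[4-(benzyloxy)-3,5-dimethoxyphenyl]-4-[3,5-dimethoxy-4-(prop-2-en-1-yloxy)phenyl]-2,3-bis(hydroxymethyl)butane-1,4-diol
Conditions: LiAlH4, THF, 0 °C → rt; then H2O, aq. NaOH
Reagents that add atoms: none
Why: LiAlH4 reduces both lactone carbonyls to primary alcohols without touching the four stereocentres or the allyl and benzyl ethers (hydride reduction of lactones to diols).

**Step 8**
Reactants: 16 the tetraol
Product: 18 (1S,3aR,4S,6aR)-1-[4-(benzyloxy)-3,5-dimethoxyphenyl]-4-[3,5-dimethoxy-4-(prop-2-en-1-yloxy)phenyl]tetrahydro-1H,3H-furo[3,4-c]furan, via bis-mesylate 17 (not isolated)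
Conditions: MsCl (2.2 equiv), pyridine, 0 °C → rt
Reagents that add atoms: none
Why: The two primary hydroxyls should be sulfonylated faster than the hindered benzylic ones, and each benzylic hydroxyl then displaces the mesylate four atoms away (two 5-exo-tet Williamson closures at primary carbons), so both benzylic centres keep their configuration and the cis ring fusion follows from C8 and C8′.

**Step 9**
Reactants: 18 the O-allyl O′-benzyl furofuran
Product: 19 4-[(1S,3aR,4S,6aR)-4-[4-(benzyloxy)-3,5-dimethoxyphenyl]tetrahydro-1H,3H-furo[3,4-c]furan-1-yl]-2,6-dimethoxyphenol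
Conditions: Pd(PPh3)4 (5 mol %), morpholine, THF, rt
Reagents that add atoms: none
Why: Zerovalent palladium ionises the aryl allyl ether to a π-allyl complex that morpholine captures (Tsuji–Trost deallylation), which frees only the phenol of the ring on C7 and leaves the benzyl ether in place.

**Step 10**
Reactants: 19 the mono-phenol furofuran
Product: 22 (4-hydroxy-3,5-dimethoxyphenyl)[(3R,4R,5S)-5-[4-(benzyloxy)-3,5-dimethoxyphenyl]-4-(hydroxymethyl)oxolan-3-yl]methanone, via quinone methide 20 (not isolated), via hemiketal 21 (not isolated)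
Conditions: DDQ (1.1 equiv), 1,4-dioxane/H2O (10:1), rt
Reagents that add atoms: water, O
Why: DDQ dehydrogenates the para-hydroxybenzylic ether C7–H of the free phenol to quinone methide 20, water adds at C7 to give hemiketal 21, and this collapses to the aryl ketone with release of the C9′ hydroxyl (DDQ benzylic oxidation of a p-hydroxybenzyl ether); the benzyl-capped ring has no free phenol and should not react, the C7 configuration is erased so both C7 epimers converge, and C4 is not involved and keeps its configuration.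

**Step 11**
Reactants: 22 O-benzylciwujiatone
Product: 23 ciwujiatone, (4-hydroxy-3,5-dimethoxyphenyl)[(3R,4R,5S)-5-(4-hydroxy-3,5-dimethoxyphenyl)-4-(hydroxymethyl)oxolan-3-yl]methanone
Conditions: H2 (1 atm), 10% Pd/C, EtOAc, rt
Reagents that add atoms: none
Why: Hydrogenolysis of the aryl benzyl ether on palladium in a neutral solvent should be much faster than reduction of the electron-rich aryl ketone or cleavage of the benzylic C–O bond of the oxolane, and the base-free conditions spare the epimerisable C4 centre.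

**Compound list**
1 | acetosyringone | CC(=O)c1cc(OC)c(O)c(OC)c1 | starting material
2 | benzyl bromide | BrCc1ccccc1 | starting material
3 | 1-[4-(benzyloxy)-3,5-dimethoxyphenyl]ethan-1-one | CC(=O)c1cc(OC)c(OCc2ccccc2)c(OC)c1 | intermediate
4 | dimethyl carbonate | COC(=O)OC | starting material
5 | methyl 3-[4-(benzyloxy)-3,5-dimethoxyphenyl]-3-oxopropanoate | COC(=O)CC(=O)c1cc(OC)c(OCc2ccccc2)c(OC)c1 | intermediate
6 | methyl bromoacetate | COC(=O)CBr | starting material
7 | dimethyl 2-[4-(benzyloxy)-3,5-dimethoxybenzoyl]butanedioate, racemic | COC(=O)CC(C(=O)OC)C(=O)c1cc(OC)c(OCc2ccccc2)c(OC)c1 | intermediate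
8 | dimethyl (2S)-2-[(S)-[4-(benzyloxy)-3,5-dimethoxyphenyl](hydroxy)methyl]butanedioate | COC(=O)[C@@H](CC(=O)OC)[C@H](O)c1cc(OC)c(OCc2ccccc2)c(OC)c1 | intermediate (not isolated)
9 | methyl (2S,3S)-2-[4-(benzyloxy)-3,5-dimethoxyphenyl]-5-oxooxolane-3-carboxylate, trans | COC(=O)[C@H]1CC(=O)O[C@@H]1c1cc(OC)c(OCc2ccccc2)c(OC)c1 | intermediate
10 | syringaldehyde | O=Cc1cc(OC)c(O)c(OC)c1 | starting material
11 | allyl bromide | C=CCBr | starting material
12 | 3,5-dimethoxy-4-(prop-2-en-1-yloxy)benzaldehyde | O=Cc1cc(OC)c(OCC=C)c(OC)c1 | intermediate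
13 | methyl (2S,3S,4R)-2-[4-(benzyloxy)-3,5-dimethoxyphenyl]-4-{[3,5-dimethoxy-4-(prop-2-en-1-yloxy)phenyl](hydroxy)methyl}-5-oxooxolane-3-carboxylate, 3,4-trans, carbinol centre mixed, present as lithium alkoxide | COC(=O)[C@H]1[C@H](C(O)c2cc(OC)c(OCC=C)c(OC)c2)C(=O)O[C@@H]1c1cc(OC)c(OCc2ccccc2)c(OC)c1 | intermediate (not isolated)
14 | methyl (2S,3S,4S)-2-[4-(benzyloxy)-3,5-dimethoxyphenyl]-4-{(S)-[3,5-dimethoxy-4-(prop-2-en-1-yloxy)phenyl](hydroxy)methyl}-5-oxooxolane-3-carboxylate, 3,4-cis, present as lithium alkoxide | COC(=O)[C@H]1[C@@H]([C@H](O)c2cc(OC)c(OCC=C)c(OC)c2)C(=O)O[C@@H]1c1cc(OC)c(OCc2ccccc2)c(OC)c1 | intermediate (not isolated)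
15 | (1S,4S,5S,8S)-4-[4-(benzyloxy)-3,5-dimethoxyphenyl]-8-[3,5-dimethoxy-4-(prop-2-en-1-yloxy)phenyl]-3,7-dioxabicyclo[3.3.0]octane-2,6-dione, cis-fused, both aryl groups exo | O=C1O[C@H](c3cc(OC)c(OCc4ccccc4)c(OC)c3)[C@H]2C(=O)O[C@H](c3cc(OC)c(OCC=C)c(OC)c3)[C@@H]12 | intermediate
16 | (1S,2R,3R,4S)-1-[4-(benzyloxy)-3,5-dimethoxyphenyl]-4-[3,5-dimethoxy-4-(prop-2-en-1-yloxy)phenyl]-2,3-bis(hydroxymethyl)butane-1,4-diol | OC[C@H]([C@H](O)c1cc(OC)c(OCc2ccccc2)c(OC)c1)[C@H](CO)[C@H](O)c1cc(OC)c(OCC=C)c(OC)c1 | intermediate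
17 | bis(methanesulfonate) of 16 at the two primary hydroxyls | CS(=O)(=O)OC[C@H]([C@H](O)c1cc(OC)c(OCc2ccccc2)c(OC)c1)[C@H](COS(C)(=O)=O)[C@H](O)c1cc(OC)c(OCC=C)c(OC)c1 | intermediate (not isolated)
18 | (1S,3aR,4S,6aR)-1-[4-(benzyloxy)-3,5-dimethoxyphenyl]-4-[3,5-dimethoxy-4-(prop-2-en-1-yloxy)phenyl]tetrahydro-1H,3H-furo[3,4-c]furan | COc1cc(cc(OC)c1OCc1ccccc1)[C@H]1OC[C@@H]2[C@@H](c3cc(OC)c(OCC=C)c(OC)c3)OC[C@H]12 | intermediate
19 | 4-[(1S,3aR,4S,6aR)-4-[4-(benzyloxy)-3,5-dimethoxyphenyl]tetrahydro-1H,3H-furo[3,4-c]furan-1-yl]-2,6-dimethoxyphenol | COc1cc(cc(OC)c1OCc1ccccc1)[C@H]1OC[C@@H]2[C@@H](c3cc(OC)c(O)c(OC)c3)OC[C@H]12 | intermediate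
20 | quinone methide of 19 (C7 exocyclic to a 2,6-dimethoxycyclohexa-2,5-dien-1-one) | COc1cc(cc(OC)c1OCc1ccccc1)[C@H]1OC[C@@H]2C(=C3C=C(OC)C(=O)C(OC)=C3)OC[C@H]12 | intermediate (not isolated)
21 | C7 hemiketal (7-hydroxy furofuran, C7 configuration undefined) | COc1cc(cc(OC)c1OCc1ccccc1)[C@H]1OC[C@@H]2C(O)(c3cc(OC)c(O)c(OC)c3)OC[C@H]12 | intermediate (not isolated)
22 | (4-hydroxy-3,5-dimethoxyphenyl)[(3R,4R,5S)-5-[4-(benzyloxy)-3,5-dimethoxyphenyl]-4-(hydroxymethyl)oxolan-3-yl]methanone | COc1cc(C(=O)[C@H]2CO[C@H](c3cc(OC)c(OCc4ccccc4)c(OC)c3)[C@H]2CO)cc(OC)c1O | intermediate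
23 | ciwujiatone | COc1cc(C(=O)[C@H]2CO[C@H](c3cc(OC)c(O)c(OC)c3)[C@H]2CO)cc(OC)c1O | target

**Step count**
Total: 11 steps. Longest linear sequence: 10 steps (steps 1–4 and 6–11, from acetosyringone); step 5 is a one-step side branch.

**Steps most likely to fail**

Step 6 (aldol and bis-lactonisation). The retro-aldol equilibration may be too slow, or the aldolate may leave by other channels: dehydration to the arylidene lactone, or ring opening by loss of carboxylate from a C3 or C8 enolate (Stobbe-type elimination), so that the cis aldolate is not drained cleanly. The fallback replaces the thermodynamic funnel by kinetic protonation. It sets out from 9 and 12 and comes back at 15. The aldol is quenched at −78 °C and trans adduct 13 is isolated. Silylation (tBuMe2SiOTf, 2,6-lutidine) should give methyl (2S,3S,4R)-2-[4-(benzyloxy)-3,5-dimethoxyphenyl]-4-{[tert-butyl(dimethyl)silyl]oxy[3,5-dimethoxy-4-(prop-2-en-1-yloxy)phenyl]methyl}-5-oxooxolane-3-carboxylate F1. Its C4 enolate (LiN(SiMe3)2, 1 equiv, THF, −78 °C) is protonated with a bulky phenol from the face away from the C3 ester, which should give the 3,4-cis silyl ether, the (2S,3S,4S) epimer F2. Desilylation with HF·pyridine frees 14, which lactonises (cat. TsOH) to 15.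

Step 10 (DDQ opening of ring A). The quinone methide may lose the C8 proton instead of adding water, the phenol may couple, or the second benzylic position may be oxidised, so regio- and chemoselectivity of the oxidation could be lost. The fallback closes only one ring and oxidises an alcohol instead of an ether. It sets out from 16 and comes back at 23. Deallylation (Pd(PPh3)4, morpholine) should give the phenolic tetraol (1S,2R,3R,4S)-1-[4-(benzyloxy)-3,5-dimethoxyphenyl]-4-(4-hydroxy-3,5-dimethoxyphenyl)-2,3-bis(hydroxymethyl)butane-1,4-diol F3. Mild acid (camphorsulfonic acid, cat., CH2Cl2, 0 °C) ionises only the para-hydroxybenzylic carbinol, and capture by the 1,4-related primary hydroxyl should give the 2,3-trans mono-oxolane (S)-[4-(benzyloxy)-3,5-dimethoxyphenyl][(3R,4R,5S)-5-(4-hydroxy-3,5-dimethoxyphenyl)-4-(hydroxymethyl)oxolan-3-yl]methanol F4. The phenol is re-benzylated (2, K2CO3, acetone) to the bis-benzyl ether of that carbinol F5. MnO2 in CH2Cl2 oxidises the remaining benzylic alcohol and not the primary one, giving di-O-benzylciwujiatone, [4-(benzyloxy)-3,5-dimethoxyphenyl][(3R,4R,5S)-5-[4-(benzyloxy)-3,5-dimethoxyphenyl]-4-(hydroxymethyl)oxolan-3-yl]methanone F6. Hydrogenolysis (H2, Pd/C, EtOAc) then gives 23. Because the core is twofold symmetric, this opposite assignment of the two aryl rings leads to the same target; the oxolane aryl centre is then set by the trans-selective cation capture and not by the catalyst.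

Step 4 (key step). Racemisation may be slow relative to reduction, or the catalyst may discriminate poorly between the α-epimers, so that the lactone forms with low enantiomeric or diastereomeric purity. The fallback is an auxiliary-controlled aldol. It sets out from 10 and 2 and comes back at 9. Benzylation of 10 with 2 (K2CO3, DMF) gives 4-(benzyloxy)-3,5-dimethoxybenzaldehyde F7. (S)-4-Benzyl-1,3-oxazolidin-2-one is acylated (nBuLi, then methyl 4-chloro-4-oxobutanoate) to methyl 4-[(4S)-4-benzyl-2-oxo-1,3-oxazolidin-3-yl]-4-oxobutanoate F8. Its Z boron enolate (Bu2BOTf, iPr2NEt, CH2Cl2, −78 °C) adds to F7 in an Evans syn aldol to give methyl (3S,4S)-3-{[(4S)-4-benzyl-2-oxo-1,3-oxazolidin-3-yl]carbonyl}-4-[4-(benzyloxy)-3,5-dimethoxyphenyl]-4-hydroxybutanoate F9. This lactonises onto the terminal ester to the trans lactone imide (4S)-4-benzyl-3-{(2S,3S)-2-[4-(benzyloxy)-3,5-dimethoxyphenyl]-5-oxooxolane-3-carbonyl}-1,3-oxazolidin-2-one F10. LiOH/H2O2 removes the auxiliary to give (2S,3S)-2-[4-(benzyloxy)-3,5-dimethoxyphenyl]-5-oxooxolane-3-carboxylic acid F11, and Me3SiCHN2 in MeOH/PhMe gives 9.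

**Further compounds**
F1 | step 6 | methyl (2S,3S,4R)-2-[4-(benzyloxy)-3,5-dimethoxyphenyl]-4-{[tert-butyl(dimethyl)silyl]oxy[3,5-dimethoxy-4-(prop-2-en-1-yloxy)phenyl]methyl}-5-oxooxolane-3-carboxylate | COC(=O)[C@H]1[C@H](C(O[Si](C)(C)C(C)(C)C)c2cc(OC)c(OCC=C)c(OC)c2)C(=O)O[C@@H]1c1cc(OC)c(OCc2ccccc2)c(OC)c1
F2 | step 6 | methyl (2S,3S,4S)-2-[4-(benzyloxy)-3,5-dimethoxyphenyl]-4-{[tert-butyl(dimethyl)silyl]oxy[3,5-dimethoxy-4-(prop-2-en-1-yloxy)phenyl]methyl}-5-oxooxolane-3-carboxylate | COC(=O)[C@H]1[C@@H](C(O[Si](C)(C)C(C)(C)C)c2cc(OC)c(OCC=C)c(OC)c2)C(=O)O[C@@H]1c1cc(OC)c(OCc2ccccc2)c(OC)c1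
F3 | step 10 | (1S,2R,3R,4S)-1-[4-(benzyloxy)-3,5-dimethoxyphenyl]-4-(4-hydroxy-3,5-dimethoxyphenyl)-2,3-bis(hydroxymethyl)butane-1,4-diol | OC[C@H]([C@H](O)c1cc(OC)c(OCc2ccccc2)c(OC)c1)[C@H](CO)[C@H](O)c1cc(OC)c(O)c(OC)c1
F4 | step 10 | (S)-[4-(benzyloxy)-3,5-dimethoxyphenyl][(3R,4R,5S)-5-(4-hydroxy-3,5-dimethoxyphenyl)-4-(hydroxymethyl)oxolan-3-yl]methanol | OC[C@@H]1[C@@H](c2cc(OC)c(O)c(OC)c2)OC[C@@H]1[C@H](O)c1cc(OC)c(OCc2ccccc2)c(OC)c1
F5 | step 10 | (S)-[4-(benzyloxy)-3,5-dimethoxyphenyl][(3R,4R,5S)-5-[4-(benzyloxy)-3,5-dimethoxyphenyl]-4-(hydroxymethyl)oxolan-3-yl]methanol | OC[C@@H]1[C@@H](c2cc(OC)c(OCc3ccccc3)c(OC)c2)OC[C@@H]1[C@H](O)c1cc(OC)c(OCc2ccccc2)c(OC)c1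
F6 | step 10 | [4-(benzyloxy)-3,5-dimethoxyphenyl][(3R,4R,5S)-5-[4-(benzyloxy)-3,5-dimethoxyphenyl]-4-(hydroxymethyl)oxolan-3-yl]methanone | OC[C@@H]1[C@@H](c2cc(OC)c(OCc3ccccc3)c(OC)c2)OC[C@@H]1C(=O)c1cc(OC)c(OCc2ccccc2)c(OC)c1
F7 | step 4 | 4-(benzyloxy)-3,5-dimethoxybenzaldehyde | O=Cc1cc(OC)c(OCc2ccccc2)c(OC)c1
F8 | step 4 | methyl 4-[(4S)-4-benzyl-2-oxo-1,3-oxazolidin-3-yl]-4-oxobutanoate | COC(=O)CCC(=O)N1[C@@H](Cc2ccccc2)COC1=O
F9 | step 4 | methyl (3S,4S)-3-{[(4S)-4-benzyl-2-oxo-1,3-oxazolidin-3-yl]carbonyl}-4-[4-(benzyloxy)-3,5-dimethoxyphenyl]-4-hydroxybutanoate | O=C(N1[C@@H](Cc2ccccc2)COC1=O)[C@@H](CC(=O)OC)[C@H](O)c1cc(OC)c(OCc2ccccc2)c(OC)c1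
F10 | step 4 | (4S)-4-benzyl-3-{(2S,3S)-2-[4-(benzyloxy)-3,5-dimethoxyphenyl]-5-oxooxolane-3-carbonyl}-1,3-oxazolidin-2-one | O=C(N1[C@@H](Cc2ccccc2)COC1=O)[C@H]1CC(=O)O[C@@H]1c1cc(OC)c(OCc2ccccc2)c(OC)c1
F11 | step 4 | (2S,3S)-2-[4-(benzyloxy)-3,5-dimethoxyphenyl]-5-oxooxolane-3-carboxylic acid | OC(=O)[C@H]1CC(=O)O[C@@H]1c1cc(OC)c(OCc2ccccc2)c(OC)c1
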